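The three phenols are masked as methyl ethers. The retrosynthesis then cuts C4–C4a of the chlorinated chromone (Friedel–Crafts), its O1–C2 bond (vinylic substitution by a chlorophenol), its C2–C3 bond (a formyl carbon on an arylacetate) and last the diaryl ether C–O bond.
Forward, rings A, B and C of the chlorine-free isoflavone arrive ready-made in calycosin. An Ullmann coupling joins the second ring B, the one-carbon unit and the chlorophenol follow, and the second pyranone closes last, at carbon.
The enabling feature lies in ring A of the chlorinated unit, where C8a bears O1, C8 bears Cl and C7 bears O. The open-chain 2-chloro-3-methoxyphenyl vinyl ether therefore has one ortho carbon filled by chlorine and a single free ortho carbon (future C4a), which lies para to the methoxy oxygen.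
The target has no stereocentre, so only the Z geometry of acrylic acid 9 matters. It comes from tosylation of a lithium-chelated enolate and a retentive addition–elimination, and acid-induced E/Z equilibration backs it up.
Key step: step 7

Assumption: 1, 3 and 7 are purchased. Compound 5 is written as the chelated Z enol of the α-formyl ester, and 6, 8 and 9 are drawn as the Z isomers the route aims at.

Step 1
Reactants: 1 calycosin (7,3'-dihydroxy-4'-methoxyisoflavone)
Product: 2 7-O-methylcalycosin, 3-(3-hydroxy-4-methoxyphenyl)-7-methoxychromen-4-one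
Conditions: MeI (1.05 equiv), K2CO3 (1.1 equiv), DMF, 0 °C to rt
Reagents that add atoms: iodomethane, CI
Why: This is a Williamson etherification under limiting base, in which the 7-OH (para to the C4 carbonyl, hence a vinylogous carboxylic acid) is far more acidic than the guaiacol-type 3'-OH, so one equivalent of base and MeI should alkylate O7 alone.

Step 2
Reactants: 2 7-O-methylcalycosin; 3 tert-butyl 2-(4-bromophenyl)acetate
Product: 4 tert-butyl 2-[4-[2-methoxy-5-(7-methoxy-4-oxochromen-3-yl)phenoxy]phenyl]acetate
Conditions: CuI (10 mol %), N,N-dimethylglycine·HCl (30 mol %), Cs2CO3, 4 Å MS, 1,4-dioxane, 90 °C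
Reagents that add atoms: none
Why: This ligand-accelerated Ullmann diaryl ether coupling is well tried on ortho-methoxyphenols and on bromophenylacetates, dry carbonate in dioxane supplies no hydroxide that could open the pyranone, and the tert-butyl ester is chosen so that the acid can later be freed without base.

Step 3
Reactants: 4 diaryl ether tert-butyl ester
Product: 5 tert-butyl (Z)-3-hydroxy-2-[4-[2-methoxy-5-(7-methoxy-4-oxochromen-3-yl)phenoxy]phenyl]prop-2-enoate (enol of the α-formyl ester)
Conditions: HCO2Me (excess), KOtBu, THF, 0 °C to rt; then cold 1 M HCl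
Reagents that add atoms: methyl formate, COC=O
Why: This crossed Claisen condensation (α-formylation of an arylacetate) is driven by the stabilised enolate of 5, the bulky ester resists methoxide, and the isoflavone should survive because alkoxide addition at its C2 is reversible without water and formate ester, base and acid quench are the classical conditions for building that ring.

Step 4
Reactants: 5 α-formyl ester (enol)
Product: 6 tert-butyl (Z)-2-[4-[2-methoxy-5-(7-methoxy-4-oxochromen-3-yl)phenoxy]phenyl]-3-(4-methylphenyl)sulfonyloxyprop-2-enoate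
Conditions: TsCl, N-methylimidazole, LiOH, CH2Cl2, 0 °C to rt
Reagents that add atoms: p-toluenesulfonyl chloride, Cc1ccc(cc1)S(=O)(=O)Cl
Why: In this O-sulfonylation of a β-dicarbonyl enolate by the TsCl–N-methylimidazole reagent, the lithium cation bridges the enolate oxygen and the ester carbonyl, so the oxygen that is tosylated sits cis to the ester and the Z enol tosylate should result.

Step 5
Reactants: 6 (Z)-enol tosylate; 7 2-chloro-3-methoxyphenol
Product: 8 tert-butyl (Z)-3-(2-chloro-3-methoxyphenoxy)-2-[4-[2-methoxy-5-(7-methoxy-4-oxochromen-3-yl)phenoxy]phenyl]prop-2-enoate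
Conditions: Cs2CO3, MeCN, 0 °C to rt (1.0 equiv of 7)
Reagents that add atoms: none
Why: In this nucleophilic vinylic substitution by addition–elimination on a β-sulfonyloxyacrylate, the phenoxide adds to the ester-activated CH carbon and tosylate departs faster than the carbanion rotates, so the Z geometry should be retained, and any E isomer is carried on because step 7 equilibrates it.

Step 6
Reactants: 8 (Z)-aryloxyacrylate tert-butyl ester
Product: 9 (Z)-3-(2-chloro-3-methoxyphenoxy)-2-[4-[2-methoxy-5-(7-methoxy-4-oxochromen-3-yl)phenoxy]phenyl]prop-2-enoic acid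
Conditions: TFA–CH2Cl2 (1:3), 0 °C to rt
Reagents that add atoms: none
Why: Acidolysis of the tert-butyl ester (alkyl–oxygen fission with loss of isobutene) frees the acid without hydroxide, which would add to C2 of the isoflavone and to the aryloxy-bearing carbon of the acrylate, while methyl ethers, aryl chloride and enol ether tolerate anhydrous TFA.

Step 7
Reactants: 9 (Z)-3-aryloxy-2-arylacrylic acid
Product: 11 bisoflavolin K trimethyl ether [8-chloro-7-methoxy-3-[4-[2-methoxy-5-(7-methoxy-4-oxochromen-3-yl)phenoxy]phenyl]chromen-4-one], via acylium ion 10 (not isolated)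
Conditions: Eaton's reagent (7.7 wt % P2O5 in MeSO3H), 0.02 M, rt to 45 °C; then ice–water
Reagents that add atoms: none
Why: Eaton's reagent dehydrates the carboxyl group of 9 to acylium ion 10, whose cationic carbon (future C4) is held beside the phenoxy ring by the Z alkene; it attacks the free ortho carbon (future C4a), and proton loss from the arenium ion gives the C4–C4a bond of 11. The closest known reaction type is the intramolecular Friedel–Crafts cycloacylation of 3-aryloxyacrylic acids to 4H-chromen-4-ones, applied here to a member that carries an aryl group on the α-carbon. The one ring formed, the pyranone of the chlorinated unit, closes as a six-membered ring by electrophilic aromatic substitution, 6-exo at the acyl carbon because the C–O multiple bond stays outside the ring, with O1, C2, C3 and C8a already coplanar. No stereocentre is created, and the geometric demand corrects itself: reversible protonation at the α-carbon of the donor–acceptor alkene lets an E isomer rotate into the Z form, which alone is drained by cyclisation, since from the E form the acyl carbon could reach only the α-aryl ring through a four-membered ring. The step needs acylation at a single ring carbon, and the substrate secures it because one of the two positions ortho to the ether oxygen is occupied by chlorine while the other gains electron density from the methoxy group across the ring. Acylation of a second molecule is held back by dilution and by protonation of the existing isoflavone carbonyl in MeSO3H, which deactivates the rings attached to it.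

Step 8
Reactants: 11 bisoflavolin K trimethyl ether
Product: 12 bisoflavolin K
Conditions: BBr3 (excess), CH2Cl2, −78 °C to rt; then ice–water
Reagents that add atoms: none
Why: In this Lewis-acid cleavage of aryl methyl ethers, BBr3 binds each methoxy oxygen and bromide removes the methyl group in an SN2 step, whereas the diaryl ether, both pyranones and the C–Cl bond offer no sp3 carbon to attack and should persist, as is usual for methylated isoflavones.

Compound list
1 | calycosin, 7-hydroxy-3-(3-hydroxy-4-methoxyphenyl)chromen-4-one | COc1ccc(-c2coc3cc(O)ccc3c2=O)cc1O | starting material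
2 | 7-O-methylcalycosin, 3-(3-hydroxy-4-methoxyphenyl)-7-methoxychromen-4-one | COc1ccc(-c2coc3cc(OC)ccc3c2=O)cc1O | intermediate
3 | tert-butyl 2-(4-bromophenyl)acetate | CC(C)(C)OC(=O)Cc1ccc(Br)cc1 | starting material
4 | tert-butyl 2-[4-[2-methoxy-5-(7-methoxy-4-oxochromen-3-yl)phenoxy]phenyl]acetate | CC(C)(C)OC(=O)Cc1ccc(Oc2cc(-c3coc4cc(OC)ccc4c3=O)ccc2OC)cc1 | intermediate
5 | tert-butyl (Z)-3-hydroxy-2-[4-[2-methoxy-5-(7-methoxy-4-oxochromen-3-yl)phenoxy]phenyl]prop-2-enoate | CC(C)(C)OC(=O)/C(=C\O)c1ccc(Oc2cc(-c3coc4cc(OC)ccc4c3=O)ccc2OC)cc1 | intermediate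
6 | tert-butyl (Z)-2-[4-[2-methoxy-5-(7-methoxy-4-oxochromen-3-yl)phenoxy]phenyl]-3-(4-methylphenyl)sulfonyloxyprop-2-enoate | CC(C)(C)OC(=O)/C(=C\OS(=O)(=O)c1ccc(C)cc1)c1ccc(Oc2cc(-c3coc4cc(OC)ccc4c3=O)ccc2OC)cc1 | intermediate
7 | 2-chloro-3-methoxyphenol | COc1cccc(O)c1Cl | starting material
8 | tert-butyl (Z)-3-(2-chloro-3-methoxyphenoxy)-2-[4-[2-methoxy-5-(7-methoxy-4-oxochromen-3-yl)phenoxy]phenyl]prop-2-enoate | CC(C)(C)OC(=O)/C(=C\Oc1cccc(OC)c1Cl)c1ccc(Oc2cc(-c3coc4cc(OC)ccc4c3=O)ccc2OC)cc1 | intermediate
9 | (Z)-3-(2-chloro-3-methoxyphenoxy)-2-[4-[2-methoxy-5-(7-methoxy-4-oxochromen-3-yl)phenoxy]phenyl]prop-2-enoic acid | OC(=O)/C(=C\Oc1cccc(OC)c1Cl)c1ccc(Oc2cc(-c3coc4cc(OC)ccc4c3=O)ccc2OC)cc1 | intermediate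
10 | acylium ion derived from 9 (Z alkene, not isolated) | O=[C+]/C(=C\Oc1cccc(OC)c1Cl)c1ccc(Oc2cc(-c3coc4cc(OC)ccc4c3=O)ccc2OC)cc1 | intermediate
11 | bisoflavolin K trimethyl ether, 8-chloro-7-methoxy-3-[4-[2-methoxy-5-(7-methoxy-4-oxochromen-3-yl)phenoxy]phenyl]chromen-4-one | COc1ccc(-c2coc3cc(OC)ccc3c2=O)cc1Oc1ccc(-c2coc3c(Cl)c(OC)ccc3c2=O)cc1 | intermediate
12 | bisoflavolin K | O=c1c(-c2ccc(O)c(Oc3ccc(-c4coc5c(Cl)c(O)ccc5c4=O)cc3)c2)coc2cc(O)ccc12 | target

Total step count: 8. Longest linear sequence: 8 steps (1 to 12); 3 and 7 enter as purchased building blocks.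

Steps most likely to fail

Step 7. Several processes may outrun ring closure. Protonation of the donor–acceptor alkene may lead to loss of CO2 or to cleavage of the vinyl C–O bond. The activated acid may also acylate the electron-rich ring B of a second molecule.
The fallback keeps the C4–C4a bond as a Friedel–Crafts acylation but makes it intermolecularly, one carbon earlier, and adds C2 afterwards. It sets out from 4.
- TFA in CH2Cl2 should give 2-[4-[2-methoxy-5-(7-methoxy-4-oxochromen-3-yl)phenoxy]phenyl]acetic acid F1.
- Heating F1 with 2-chlororesorcinol in BF3·OEt2 at 85 °C should acylate the resorcinol at its only activated kind of position, giving 1-(3-chloro-2,4-dihydroxyphenyl)-2-[4-[2-methoxy-5-(7-methoxy-4-oxochromen-3-yl)phenoxy]phenyl]ethanone F2.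
- DMF and MeSO2Cl in the presence of BF3·OEt2 at 60 °C then supply C2 and should close 8-chloro-7-hydroxy-3-[4-[2-methoxy-5-(7-methoxy-4-oxochromen-3-yl)phenoxy]phenyl]chromen-4-one F3.
- The BBr3 conditions of step 8 take F3 back to the route at 12.

Step 5. The phenoxide may attack the sulfur of the enol tosylate in place of the vinylic carbon, which transfers the sulfonyl group and regenerates the enolate. Reversible re-addition of phenoxide may also erode the alkene geometry.
The fallback makes the vinyl C–O bond on a small halide and forms the bond between the α-carbon and the aryl ring last, by cross-coupling. It sets out from 2 and 7.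
- tert-Butyl propiolate and Br2 (CH2Cl2, 0 °C, anti addition) should give tert-butyl (E)-2,3-dibromoprop-2-enoate F4.
- Phenol 7 with K2CO3 in MeCN should displace the β-bromide by addition–elimination to give tert-butyl (E)-2-bromo-3-(2-chloro-3-methoxyphenoxy)prop-2-enoate F5, in which aryloxy and ester groups are already cis.
- In parallel, 2 and 1-bromo-4-iodobenzene under the conditions of step 2 should couple at the iodide to give 3-[3-(4-bromophenoxy)-4-methoxyphenyl]-7-methoxychromen-4-one F6.
- Miyaura borylation of F6 (B2pin2, Pd(dppf)Cl2, KOAc, dioxane, 85 °C) should give 7-methoxy-3-[4-methoxy-3-[4-(4,4,5,5-tetramethyl-1,3,2-dioxaborolan-2-yl)phenoxy]phenyl]chromen-4-one F7.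
- Suzuki–Miyaura coupling of F5 with F7 (Pd(PPh3)4, K3PO4, dioxane–water, 70 °C) proceeds with retention at the alkene and leaves the aryl chloride alone. It comes back to the route at 8.

Step 3. Alkoxide may open the pyranone of the calycosin unit. The ester enolate may add to C2 of another isoflavone before formate traps it. Methoxide may also exchange the tert-butyl ester.
The fallback avoids a free enolate and alkoxide base by a neutral aminomethylenation. It sets out from 4.
- tert-Butoxybis(dimethylamino)methane (Bredereck's reagent) in toluene at 90 °C should give tert-butyl (E)-3-(dimethylamino)-2-[4-[2-methoxy-5-(7-methoxy-4-oxochromen-3-yl)phenoxy]phenyl]prop-2-enoate F8.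
- Brief hydrolysis with 1 M HCl in THF at rt unmasks the formyl group and re-closes any pyranone opened by dimethylamine. It comes back to the route at 5.

Further compounds
F1 | step 7 | 2-[4-[2-methoxy-5-(7-methoxy-4-oxochromen-3-yl)phenoxy]phenyl]acetic acid | OC(=O)Cc1ccc(Oc2cc(-c3coc4cc(OC)ccc4c3=O)ccc2OC)cc1
F2 | step 7 | 1-(3-chloro-2,4-dihydroxyphenyl)-2-[4-[2-methoxy-5-(7-methoxy-4-oxochromen-3-yl)phenoxy]phenyl]ethanone | O=C(Cc1ccc(Oc2cc(-c3coc4cc(OC)ccc4c3=O)ccc2OC)cc1)c1ccc(O)c(Cl)c1O
F3 | step 7 | 8-chloro-7-hydroxy-3-[4-[2-methoxy-5-(7-methoxy-4-oxochromen-3-yl)phenoxy]phenyl]chromen-4-one | COc1ccc(-c2coc3cc(OC)ccc3c2=O)cc1Oc1ccc(-c2coc3c(Cl)c(O)ccc3c2=O)cc1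
F4 | step 5 | tert-butyl (E)-2,3-dibromoprop-2-enoate | Br/C=C(/Br)C(=O)OC(C)(C)C
F5 | step 5 | tert-butyl (E)-2-bromo-3-(2-chloro-3-methoxyphenoxy)prop-2-enoate | COc1cccc(O/C=C(/Br)C(=O)OC(C)(C)C)c1Cl
F6 | step 5 | 3-[3-(4-bromophenoxy)-4-methoxyphenyl]-7-methoxychromen-4-one | COc1ccc(-c2coc3cc(OC)ccc3c2=O)cc1Oc1ccc(Br)cc1
F7 | step 5 | 7-methoxy-3-[4-methoxy-3-[4-(4,4,5,5-tetramethyl-1,3,2-dioxaborolan-2-yl)phenoxy]phenyl]chromen-4-one | COc1ccc(-c2coc3cc(OC)ccc3c2=O)cc1Oc1ccc(B2OC(C)(C)C(C)(C)O2)cc1
F8 | step 3 | tert-butyl (E)-3-(dimethylamino)-2-[4-[2-methoxy-5-(7-methoxy-4-oxochromen-3-yl)phenoxy]phenyl]prop-2-enoate | CC(C)(C)OC(=O)/C(=C/N(C)C)c1ccc(Oc2cc(-c3coc4cc(OC)ccc4c3=O)ccc2OC)cc1
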